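The runs stem from a simulated flask for an exercise.

**Quick number.** Take the blue flask from its balance and leave the rate law aside: you wanted a number quickly, and the charges already carry most of it. This is what we both have.

| flask | substrate | reagent | free catalyst | time |
|---|---|---|---|---|
| ochre | 0.100 M | 0.0800 M | 0.00200 M |  |
| amber | 0.100 M | 0.0800 M | 0.00600 M |  |
| violet | 0.150 M | 0.0800 M | 0.00200 M |  |
| blue | 0.210 M | 0.0800 M | 0.00200 M | 17 h |

| run | time / h | [substrate] / M |
|---|---|---|
| ochre run | 3.4 | 0.0514 |
| ochre run | 6.8 | 0.0369 |
| ochre run | 10 | 0.0320 |
| ochre run | 14 | 0.0284 |
| ochre run | 17 | 0.0274 |
| amber run | 3.4 | 0.0354 |
| amber run | 6.8 | 0.0265 |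
| amber run | 10 | 0.0244 |
| amber run | 14 | 0.0234 |
| amber run | 17 | 0.0228 |
| violet run | 3.4 | 0.0897 |
| violet run | 6.8 | 0.0774 |
| violet run | 10 | 0.0751 |
| violet run | 14 | 0.0730 |
| violet run | 17 | 0.0726 |

(standard deviation of a reading: 3 × 10⁻⁴ M)

1. the power of [free catalyst] that the first rate follows, about the charge of the ochre run; measure it at two percent of substrate made into target
2. the power of [substrate] that the first rate follows, about the charge of the ochre run; measure it at two percent of substrate made into target (one fixed amount of target, the same in the runs compared)
3. substrate in the blue run at 17 h, as a share of the substrate charged

- Overall: substrate + reagent -> target, with free catalyst as catalyst.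
- Constant volume, constant temperature.
- Readings of a species count what is bound in complexes too.
- An order is taken over about fifteen percent of the charge, up and down.

**Frozen difference.** The overall equation spends one substrate and one reagent for each target made, so the difference c(substrate) minus c(reagent) should stay nearly constant through a run, and c(substrate) can fall no lower than this standing excess while reagent, the limiting reagent, is what stops the reaction. In the blue flask, where reagent is charged below substrate, the standing excess is 0.130 M, which is 61.9% of the substrate charged.

**Testing it.** At 17 h, the ochre run reads 0.00740 M above its own excess, and the violet run reads 0.00260 M above its own, a narrower gap at the same free catalyst charge with a larger excess. The blue flask has the same free catalyst and a larger excess still, so I expect its gap to be no wider than the violet one. Adding the violet gap to the blue excess, as the widest gap I expect, I commit to 63.1% of the substrate charged, as an estimate from the high side.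

**Your forecast.** You give 0.8 for the catalyst order, 0.85 for the substrate order and 62.2% for the blue flask, noting that “reagent is nearly consumed”. I take your orders as they stand, but my blue share is higher than yours.

**What came.**

    2 free catalyst ⇌ catalyst dimer, settled at all times (352.0 /M)
    free catalyst + substrate + reagent → target + free catalyst (4428 /M²/h)
    target + reagent → side product (0.3672 /M/h)
    free catalyst + substrate ⇌ idle catalyst-substrate complex, settled at all times (6.110 /M)

The orders come out at 0.78 in free catalyst and 0.81 in substrate, and the blue flask holds 62.9% of the substrate charged at 17 h, which is 0.00201 M above its excess of 0.130 M. The idle catalyst-substrate complex holds the substrate order about the ochre charge below one, because substrate that raises the rate also ties up free catalyst: the same ochre charge without that complex gives a substrate order of 1.0.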